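Amounts first: 0.15 M of substrate meets 3.00 equiv of first nucleophile in Monday's flask and 9.00 equiv in Sunday's, so substrate is the limiting reagent. I write its balance: substrate charged equals substrate left, plus target, plus whatever else the lost substrate became.

| setting | spring | winter | autumn | Monday's | Sunday's |
|---|---|---|---|---|---|
| substrate | 0.15 M | 0.15 M | 0.15 M | 0.15 M | 0.15 M |
| first nucleophile | 3.7 equiv | 4.8 equiv | 6.5 equiv | 3.00 equiv | 9.00 equiv |
| gas | 8.9 mM (held) | 8.9 mM (held) | 8.9 mM (held) | 8.9 mM (held) | 8.9 mM (held) |
| remark | run made earlier | run made earlier | run made earlier |  |  |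
| time |  |  |  | 2.0 h | 0.60 h |

| run | time / min | target / % | substrate / % |
|---|---|---|---|
| spring | 25.0 | 13.6 | 75.1 |
| spring | 50.0 | 21.6 | 56.2 |
| spring | 80.0 | 27.6 | 40.8 |
| spring | 90.0 | 29.8 | 35.9 |
| spring | 120 | 33.9 | 25.4 |
| winter | 10.0 | 6.9 | 88.5 |
| winter | 30.0 | 16.3 | 71.0 |
| winter | 60.0 | 26.2 | 50.3 |
| winter | 80.0 | 31.2 | 39.6 |
| winter | 120 | 38.9 | 25.6 |
| autumn | 10.0 | 7.2 | 89.3 |
| autumn | 20.0 | 12.6 | 78.5 |
| autumn | 30.0 | 18.7 | 70.7 |
| autumn | 60.0 | 29.9 | 50.0 |
| autumn | 120 | 42.5 | 25.3 |

(standard deviation of a reading: 0.5 percentage points)

- what was read earlier has a scatter of 0.5 percentage points, one standard deviation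
- at the start none of the gas is in solution
- a reading or a percentage of target counts all its forms, free or not

* the flask that ends with the higher amount of target, in percent of the substrate charged, or "neither" when 2 percentage points or less lies between them (Monday's / Sunday's / neither)
* final target, as a percentage of the substrate charged, in Monday's
* final target, as a percentage of the substrate charged, in Sunday's

I start with what is lost. At 120 min the three runs read 25.4%, 25.6% and 25.3% of substrate, though their first nucleophile runs from 3.7 equiv to 6.5 equiv. So I take one first-order decay, read from the autumn run as 0.0115 /min. That loses 74.7% in Monday's flask and 33.8% in Sunday's.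

Next I split the loss. My quantity is the odds per equivalent, a selectivity factor: target divided by the substrate lost to anything else, divided by the equivalents charged. The last readings give 0.225, 0.228 and 0.203, with mean 0.219. Target is then the loss times odds over one plus odds, which gives Monday's 29.6%.

The weak link is Sunday's flask, which stops at 0.60 h while that factor was read at 120 min. Read at 30.0 min, the winter and autumn runs give 0.267 and 0.271, both higher than the late mean. With their mean 0.269, Sunday's comes to 23.9%, though 9.00 equiv lies beyond the runs. I commit to Monday's, by 5.7 percentage points, more than the margin.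

The forecast also chooses Monday's, with 30% (27.5% to 32%) and 23.5% (21.5% to 25.5%), noting that “Selectivity also falls with time by a similar amount in every run”.

    crystals ⇌ target, rate k1*(cs1 - [target]) while solid is left; crystals form when [target] > cs1 (solubility = 18.0 mM, k = 0.0530 /s)
    second nucleophile + intermediate → other capture product (k = 15.0 /M/s)
    intermediate → solvolysis product (k = 0.0240 /s)
    gas ⇌ second nucleophile, rate k4*(csat - [second nucleophile]) (kL = 0.00200 /s)
    intermediate → side product (k = 2.80 × 10⁻⁴ /s)
    first nucleophile + intermediate → target (k = 0.150 /M/s)
    substrate → intermediate (k = 1.90 × 10⁻⁴ /s)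

Monday's flask gives 30.7% and Sunday's 23.0%, crystals counted in target. Beside Monday's target stands 32.2% of other capture product. Monday's odds per equivalent come out at 0.233. For the forecast's choice to fall, Monday's lead of 7.7 points has to shrink to 2 points. A neighbour flask like Monday's, with 1.80 equiv of first nucleophile, reckons at 21.1% with the 0.219 read from the runs, and it stands at 23.1%, level with Sunday's 23.0%.

The earlier runs and the new flask were generated by integration for an exercise; the scatter is artificial.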